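## Retrosynthetic overview
1. The target comes from one global hydrogenation of a bis-O-benzyl chalcone, which saturates the C=C and cleaves both OBn groups.
2. The chalcone Cα=Cβ bond is the key disconnection: a Claisen–Schmidt crossed aldol condensation of benzaldehyde with the fully substituted 4-OBn/2-OMe acetophenone.
3. The O-substitution pattern is set by chelation control on 2,4-dihydroxy-3-(2-hydroxybenzyl)acetophenone. The two free OH groups are benzylated first, then the H-bonded 2-OH is methylated.
4. That triol ketone comes from Friedel–Crafts acetylation and BBr3 demethylation of 1,3-dimethoxy-2-(2-methoxybenzyl)benzene. This in turn comes from ortho-lithiated 1,3-dimethoxybenzene and 2-methoxybenzaldehyde, followed by ionic reduction.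
5. No ring is formed; all three benzene rings are bought intact.

Assumption: the target SMILES has no stereocentre and no stereogenic double bond, so it is achiral and needs no enantiocontrol; the racemic carbinol centres in 4 and 11 are erased later.

## Route

Step 1
Reactants: 1 1,3-dimethoxybenzene; 2 2-methoxybenzaldehyde
Product: 4 (2,6-dimethoxyphenyl)(2-methoxyphenyl)methanol (racemic), via 2,6-dimethoxyphenyllithium 3 (not isolated)
Conditions: n-BuLi (1.1 equiv), THF, 0 °C → rt, 2 h; then 2, −78 °C → rt; H2O quench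
Reagents that add atoms: none
Why: In this directed ortho-metalation both OMe groups steer n-BuLi to C2 only, and the aryllithium adds 1,2 to the non-enolisable aldehyde, giving a racemic carbinol centre that step 2 removes.

Step 2
Reactants: 4 (2,6-dimethoxyphenyl)(2-methoxyphenyl)methanol
Product: 5 1,3-dimethoxy-2-(2-methoxybenzyl)benzene
Conditions: Et3SiH (3 equiv), TFA (5 equiv), CH2Cl2, 0 °C, 1 h
Reagents that add atoms: none
Why: In this ionic hydrogenation TFA ionises the doubly benzylic alcohol to a cation stabilised by three ortho-OMe groups, and Et3SiH traps it irreversibly by hydride transfer.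

Step 3
Reactants: 5 1,3-dimethoxy-2-(2-methoxybenzyl)benzene
Product: 6 1-[2,4-dimethoxy-3-(2-methoxybenzyl)phenyl]ethanone
Conditions: AcCl (1.1 equiv), SnCl4 (1.2 equiv), CH2Cl2, −10 → 0 °C, 2 h; ice/1 M HCl
Reagents that add atoms: acetyl chloride, CC(=O)Cl
Why: In this Friedel–Crafts acylation C4 (equal to C6 by symmetry) of the resorcinol ring is the only site ortho/para to two OMe groups and far outruns the singly activated anisole ring, while the acyl group blocks a second acylation and mild SnCl4 spares the ethers and the diarylmethane.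

Step 4
Reactants: 6 1-[2,4-dimethoxy-3-(2-methoxybenzyl)phenyl]ethanone
Product: 7 1-[2,4-dihydroxy-3-(2-hydroxybenzyl)phenyl]ethanone
Conditions: BBr3 (5 equiv), CH2Cl2, −78 °C → rt, 16 h; ice-water
Reagents that add atoms: none
Why: Excess BBr3 cleaves all three aryl methyl ethers by Lewis-acid-assisted SN2 attack of bromide on methyl, and the aryl ketone and the diarylmethane link tolerate these conditions.

Step 5
Reactants: 7 1-[2,4-dihydroxy-3-(2-hydroxybenzyl)phenyl]ethanone
Product: 8 1-{4-(benzyloxy)-3-[2-(benzyloxy)benzyl]-2-hydroxyphenyl}ethanone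
Conditions: BnBr (2.1 equiv), K2CO3 (2.5 equiv), acetone, reflux, 8 h
Reagents that add atoms: benzyl bromide, BrCc1ccccc1
Why: In this chelation-controlled Williamson etherification the acidic 4-OH and the ordinary B-ring phenol alkylate, whereas the 2-OH is hydrogen-bonded to the carbonyl, flanked on both sides, and unreactive with a weak base and limited BnBr.

Step 6
Reactants: 8 1-{4-(benzyloxy)-3-[2-(benzyloxy)benzyl]-2-hydroxyphenyl}ethanone
Product: 9 1-{4-(benzyloxy)-3-[2-(benzyloxy)benzyl]-2-methoxyphenyl}ethanone
Conditions: MeI (3 equiv), K2CO3 (3 equiv), DMF, 45 °C, 12 h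
Reagents that add atoms: iodomethane, CI
Why: In this Williamson O-methylation the polar aprotic solvent and excess of the small electrophile MeI overcome the chelation of the only remaining OH, while K2CO3 is too weak to enolise the ketone and the benzyl ethers are inert.

Step 7 (key C–C bond formation)
Reactants: 9 1-{4-(benzyloxy)-3-[2-(benzyloxy)benzyl]-2-methoxyphenyl}ethanone; 10 benzaldehyde
Product: 12 (E)-1-{4-(benzyloxy)-3-[2-(benzyloxy)benzyl]-2-methoxyphenyl}-3-phenylprop-2-en-1-one, via racemic beta-hydroxy ketone aldol adduct 11 (not isolated)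
Conditions: PhCHO (1.2 equiv), KOH (50% aq, 3 equiv), EtOH–THF 2:1, rt, 24 h
Reagents that add atoms: none
Why: In this Claisen–Schmidt crossed aldol condensation only 9 can enolise and only 10 is an aldehyde electrophile, E1cB loss of water drives the reaction to the conjugated E-enone, and with no free 2'-OH no flavanone can form.

Step 8
Reactants: 12 (E)-1-{4-(benzyloxy)-3-[2-(benzyloxy)benzyl]-2-methoxyphenyl}-3-phenylprop-2-en-1-one
Product: 14 1-[4-hydroxy-3-(2-hydroxybenzyl)-2-methoxyphenyl]-3-phenylpropan-1-one (target), via bis-O-benzyl dihydrochalcone 13 (not isolated)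
Conditions: H2 (1 atm), 10% Pd/C, EtOAc–MeOH 1:1, rt, 6–12 h, stopped when 13 is consumed
Reagents that add atoms: none
Why: In this catalytic hydrogenation with hydrogenolysis the enone C=C saturates first and both aryl benzyl ethers then cleave, while the electron-rich aryl ketone, the OMe group and the diarylmethane C–C bond survive at 1 atm in neutral solvent.

## Compound list
1 | 1,3-dimethoxybenzene | COc1cccc(OC)c1 | starting material
2 | 2-methoxybenzaldehyde | COc1ccccc1C=O | starting material
3 | 2,6-dimethoxyphenyllithium | [Li]c1c(OC)cccc1OC | intermediate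
4 | (2,6-dimethoxyphenyl)(2-methoxyphenyl)methanol (racemic) | COc1ccccc1C(O)c1c(OC)cccc1OC | intermediate
5 | 1,3-dimethoxy-2-(2-methoxybenzyl)benzene | COc1ccccc1Cc1c(OC)cccc1OC | intermediate
6 | 1-[2,4-dimethoxy-3-(2-methoxybenzyl)phenyl]ethanone | CC(=O)c1ccc(OC)c(Cc2ccccc2OC)c1OC | intermediate
7 | 1-[2,4-dihydroxy-3-(2-hydroxybenzyl)phenyl]ethanone | CC(=O)c1ccc(O)c(Cc2ccccc2O)c1O | intermediate
8 | 1-{4-(benzyloxy)-3-[2-(benzyloxy)benzyl]-2-hydroxyphenyl}ethanone | CC(=O)c1ccc(OCc2ccccc2)c(Cc2ccccc2OCc2ccccc2)c1O | intermediate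
9 | 1-{4-(benzyloxy)-3-[2-(benzyloxy)benzyl]-2-methoxyphenyl}ethanone | CC(=O)c1ccc(OCc2ccccc2)c(Cc2ccccc2OCc2ccccc2)c1OC | intermediate
10 | benzaldehyde | O=Cc1ccccc1 | starting material
11 | 1-{4-(benzyloxy)-3-[2-(benzyloxy)benzyl]-2-methoxyphenyl}-3-hydroxy-3-phenylpropan-1-one (racemic aldol adduct) | COc1c(C(=O)CC(O)c2ccccc2)ccc(OCc2ccccc2)c1Cc1ccccc1OCc1ccccc1 | intermediate
12 | (E)-1-{4-(benzyloxy)-3-[2-(benzyloxy)benzyl]-2-methoxyphenyl}-3-phenylprop-2-en-1-one | COc1c(C(=O)/C=C/c2ccccc2)ccc(OCc2ccccc2)c1Cc1ccccc1OCc1ccccc1 | intermediate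
13 | 1-{4-(benzyloxy)-3-[2-(benzyloxy)benzyl]-2-methoxyphenyl}-3-phenylpropan-1-one | COc1c(C(=O)CCc2ccccc2)ccc(OCc2ccccc2)c1Cc1ccccc1OCc1ccccc1 | intermediate
14 | 1-[4-hydroxy-3-(2-hydroxybenzyl)-2-methoxyphenyl]-3-phenylpropan-1-one | COc1c(C(=O)CCc2ccccc2)ccc(O)c1Cc1ccccc1O | target

## Summary
Total step count: 8. Longest linear sequence: 8 steps (1 → 14, fully linear).

## Three steps most likely to fail

**Step 3.** The risks are competing acylation of the anisole ring and acid-induced loss of the electron-rich 2-methoxybenzyl group. The fallback sets out from 5 and reverses the order of events. BBr3 in CH2Cl2 first gives 2-(2-hydroxybenzyl)benzene-1,3-diol F1. A Houben–Hoesch reaction follows (MeCN, ZnCl2, dry HCl, Et2O, 0 °C), which C-acylates only resorcinol-type rings. It gives 1-[2,4-dihydroxy-3-(2-hydroxybenzyl)phenyl]ethan-1-iminium chloride F2. Boiling water hydrolyses F2, along with any B-ring imidate. The fallback comes back to the route at 7, bypassing 6.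

**Step 5.** The risks are over-benzylation of the chelated 2-OH and incomplete benzylation of the B-ring phenol. The fallback sets out from 7 and gives up selective alkylation in favour of selective dealkylation. Excess BnBr with K2CO3 in DMF at 80 °C gives 1-{2,4-bis(benzyloxy)-3-[2-(benzyloxy)benzyl]phenyl}ethanone F3. MgBr2·OEt2 in toluene–Et2O at reflux then chelates the carbonyl and removes only the benzyl ether ortho to it. The fallback comes back to the route at 8.

**Step 8.** The risks are over-reduction of the aryl ketone on Pd and sluggish hydrogenolysis of the hindered ethers. The fallback sets out from 12 and uses no H2/Pd at all.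
- Rhodium-catalysed 1,4-hydrosilylation (Et3SiH, 1 mol % RhCl(PPh3)3, toluene, 50 °C) gives (Z)-{1-{4-(benzyloxy)-3-[2-(benzyloxy)benzyl]-2-methoxyphenyl}-3-phenylprop-1-en-1-yl}oxy(triethyl)silane F4.
- Treatment of F4 with 1 M HCl in THF gives 13, now isolated.
- The two benzyl ethers are then removed without reduction, using BCl3 (3 equiv) and pentamethylbenzene in CH2Cl2 at −78 °C for 30 min.
- The reaction is quenched cold with MeOH, so that the 2'-OMe next to the carbonyl is not attacked.

The fallback comes back to the route at 14.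

## Further compounds
F1 | step 3 | 2-(2-hydroxybenzyl)benzene-1,3-diol | Oc1ccccc1Cc1c(O)cccc1O
F2 | step 3 | 1-[2,4-dihydroxy-3-(2-hydroxybenzyl)phenyl]ethan-1-iminium chloride | CC(=[NH2+])c1ccc(O)c(Cc2ccccc2O)c1O.[Cl-]
F3 | step 5 | 1-{2,4-bis(benzyloxy)-3-[2-(benzyloxy)benzyl]phenyl}ethanone | CC(=O)c1ccc(OCc2ccccc2)c(Cc2ccccc2OCc2ccccc2)c1OCc1ccccc1
F4 | step 8 | (Z)-{1-{4-(benzyloxy)-3-[2-(benzyloxy)benzyl]-2-methoxyphenyl}-3-phenylprop-1-en-1-yl}oxy(triethyl)silane | CC[Si](CC)(CC)O/C(=C\Cc1ccccc1)c1ccc(OCc2ccccc2)c(Cc2ccccc2OCc2ccccc2)c1OC
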